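The easy step came first: I counted partner, since in the earlier runs a substrate that became intermediate C seemed to have taken one partner, and one that became trapped intermediate a second.

| setting | theta | epsilon | gamma | flask |
|---|---|---|---|---|
| substrate | 0.30 M | 0.30 M | 0.45 M | 0.30 M |
| partner | 0.15 M (in portions, 3) | 0.60 M (in portions, 3) | 0.30 M (in portions, 3) | 0.300 M (in portions, 3) |
| capture agent | 0.30 M | 0.30 M | 0.30 M | 0.300 M |
| remark | run made earlier; portions every 50 s | run made earlier; portions every 50 s | run made earlier; portions every 50 s | the portions of partner follow each other after 50 s, the first at the start |
| time |  |  |  | 30 h |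

| run | time / h | substrate / % | intermediate C / % | trapped intermediate / % |
|---|---|---|---|---|
| theta | 2.50 | 52 | 49 | 3 |
| theta | 6.00 | 52 | 52 | 0 |
| theta | 12.0 | 48 | 51 | 0 |
| theta | 30.0 | 49 | 49 | 0 |
| epsilon | 4.00 | 0 | 17 | 80 |
| epsilon | 10.0 | 0 | 5 | 89 |
| epsilon | 20.0 | 0 | 2 | 91 |
| epsilon | 30.0 | 0 | 2 | 92 |
| gamma | 4.00 | 31 | 65 | 0 |
| gamma | 10.0 | 31 | 68 | 0 |
| gamma | 20.0 | 33 | 70 | 0 |
| gamma | 30.0 | 32 | 68 | 0 |

(each reading ± 2 percentage points)

- the numbers in the tables scatter by 2 percentage points (one standard deviation)
- the reaction counts as stopped when no species that holds the substrate changes by six tenths of a point or more over the second half of the time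

- which holds at 30 h: what has brought the reaction to rest, or that it has not come to rest (forward and back rates have come level / the partner has run out first / it is still moving)
- conversion of substrate at 30 h
- amount of intermediate C at 30 h, in percent of the substrate charged
- amount of trapped intermediate at 30 h, in percent of the substrate charged

From the balance of the partner I took 1.00 for this flask as the partner equivalents, c_partner/c_substrate, the partner charged per substrate charged: once the partner is used up, conversion plus whatever has taken a second partner, which the runs read as trapped intermediate, should equal this number, as fractions of the substrate. Theta, at 0.500, read intermediate C 49% at 30.0 h with substrate 49% beside it, and gamma, at 0.667, read 68% with substrate 32%, so in these two runs the partner acted as limiting reagent and the number matched the reading of intermediate C within the scatter. Epsilon, at 2.00, read substrate 0% and trapped intermediate 92%. For this flask the balance puts the substrate left level with what has taken a second partner but does not say how large both are, so one number was not enough: no earlier run stood at this ratio.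

The forecast gave conversion 97% (93% to 99.5%), intermediate C 94% (87% to 98%) and trapped intermediate 3% (0.5% to 7%), and its verdict was "it is still moving", on the ground that “That level would still be falling by more than 0.6 point”.

The flask gave conversion 98.2%, intermediate C 96.4% and trapped intermediate 1.76%, within the forecast's tolerance, but its end was "the partner has run out first".

    partner + intermediate C → intermediate D (k = 0.130 M⁻¹ min⁻¹)
    intermediate E → target (k = 0.120 min⁻¹)
    intermediate B → intermediate C (k = 0.0460 min⁻¹)
    intermediate A ⇌ intermediate B (K = 28.0, k = 0.0270 min⁻¹)
    capture agent + intermediate D → trapped intermediate (k = 0.570 M⁻¹ min⁻¹)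
    intermediate D → intermediate E (k = 0.00530 min⁻¹)
    substrate + partner → intermediate A (k = 3.10 M⁻¹ min⁻¹)

In this flask the partner stood at 0% of its charge at 15.0 h, and the substrate stood at 1.81% then and 1.81% at 30.0 h; conversion, trapped intermediate and target together came to 100% of the substrate charged, against equivalents of 100%. The neighbouring flask with 0.18 M of partner has equivalents of 0.600, so I expected that fraction as conversion. It gave partner 0%, trapped intermediate 0.00850%, and conversion 60.0%.

Readings and results were generated by integration from invented constants; scatter was added.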